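**Retrosynthetic overview**

- Numbering: ring C1 (O-angelate), C2=C3 (3-Me), C4 (OAc), C5, C6 (side chain); chain C7 (Me), C8, C9 (OAc), C10=C11. The strategy rests on the single cyclohexene ring, whose trans vicinal pair C1(O)/C6 lies next to the C2=C3(Me)–C4(O) unit, i.e. a 4-oxy-2-methylcyclohex-2-enone.
- Endgame: 21 ⇐ Mitsunobu inversion at C4 of Luche alcohol 20 ⇐ angelate enone 19 ⇐ acylation of the C1 hydroxyl of 16 ⇐ silyloxy enone 15.
- Ring formation (the only ring, one operation): 15 ⇐ silyloxyacetaldehyde 12 (C1–C2) + ethyl enone 11 (C3–C6 and the chain), by amine-catalysed Michael addition (C1–C6) and aldol condensation (C2=C3).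
- 11 ⇐ aldehyde 9 + ketophosphonate 10 (C5=C6); 9 ⇐ (S)-3-bromo-2-methylpropan-1-ol 1 (C6–C8, fixes C7) + 3-methylbut-2-enoyl chloride 3 (C9–C11), by zinc-mediated acylation and CBS reduction (sets C9).

Key step: step 8

Assumption: the α-silyloxy aldehyde is taken to react through its E-enamine on the face remote from the diarylmethyl group, as alkanals do; on this basis the (R)-catalyst is chosen to give (S) at C1.

**Route**

Step 1
Reactants: 1 (S)-3-bromo-2-methylpropan-1-ol
Product: 2 (S)-(3-bromo-2-methylpropoxy)(tert-butyl)dimethylsilane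
Conditions: TBSCl, imidazole, CH2Cl2, 0 °C → rt
Reagents that add atoms: tert-butyldimethylsilyl chloride, CC(C)(C)[Si](C)(C)Cl
Why: Standard silylation of a primary alcohol; the weak base avoids oxetane formation and the C7 centre is not touched.

Step 2
Reactants: 2 (S)-(3-bromo-2-methylpropoxy)(tert-butyl)dimethylsilane; 3 3-methylbut-2-enoyl chloride
Product: 5 (R)-7-(tert-butyldimethylsilyloxy)-2,6-dimethylhept-2-en-4-one, via alkylzinc bromide 4 (not isolated)
Conditions: Zn dust (activated with BrCH2CH2Br, Me3SiCl), LiCl, THF, 50 °C; then 3, Pd(PPh3)4 (3 mol%), THF, 0 °C → rt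
Reagents that add atoms: none
Why: LiCl-promoted zinc insertion into the primary bromide followed by palladium-catalysed Negishi acylation should stop cleanly at the ketone; the stereocentre is β to zinc and is retained.

Step 3
Reactants: 5 (R)-7-(tert-butyldimethylsilyloxy)-2,6-dimethylhept-2-en-4-one
Product: 6 (4R,6R)-7-(tert-butyldimethylsilyloxy)-2,6-dimethylhept-2-en-4-ol
Conditions: (S)-Me-CBS oxazaborolidine [(S)-1-methyl-3,3-diphenyltetrahydro-1H,3H-pyrrolo[1,2-c][1,3,2]oxazaborole] (20 mol%), catecholborane, toluene, −78 °C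
Reagents that add atoms: none
Why: Corey–Bakshi–Shibata reduction in which the isobutenyl group acts as the large substituent, so the (S)-catalyst should deliver hydride to the Si face and set C9 as R; catecholborane at low temperature avoids hydroboration and 1,4-reduction.

Step 4
Reactants: 6 (4R,6R)-7-(tert-butyldimethylsilyloxy)-2,6-dimethylhept-2-en-4-ol
Product: 7 (4R,6R)-7-(tert-butyldimethylsilyloxy)-2,6-dimethylhept-2-en-4-yl acetate
Conditions: Ac2O, pyridine, DMAP (cat.), CH2Cl2, 0 °C → rt
Reagents that add atoms: acetic anhydride, CC(=O)OC(C)=O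
Why: DMAP-catalysed acetylation of the secondary allylic alcohol under basic conditions, which cannot ionise the allylic C–O bond.

Step 5
Reactants: 7 (4R,6R)-7-(tert-butyldimethylsilyloxy)-2,6-dimethylhept-2-en-4-yl acetate
Product: 8 (4R,6R)-7-hydroxy-2,6-dimethylhept-2-en-4-yl acetate
Conditions: HF·pyridine, pyridine, THF, 0 °C → rt
Reagents that add atoms: none
Why: Buffered fluoride desilylation of a primary silyl ether; the allylic acetate should survive and acyl migration to the remote primary hydroxyl is slow.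

Step 6
Reactants: 8 (4R,6R)-7-hydroxy-2,6-dimethylhept-2-en-4-yl acetate
Product: 9 (4R,6R)-2,6-dimethyl-7-oxohept-2-en-4-yl acetate
Conditions: Dess–Martin periodinane, CH2Cl2, 0 °C → rt
Reagents that add atoms: none
Why: Dess–Martin oxidation under near-neutral conditions should give the α-branched aldehyde without epimerisation at C7; it is used directly.

Step 7
Reactants: 9 (4R,6R)-2,6-dimethyl-7-oxohept-2-en-4-yl acetate; 10 diethyl (2-oxobutyl)phosphonate
Product: 11 (4E,6R,8R)-6,10-dimethyl-3-oxoundeca-4,9-dien-8-yl acetate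
Conditions: LiCl, i-Pr2NEt, MeCN, rt
Reagents that add atoms: none
Why: Horner–Wadsworth–Emmons olefination under Masamune–Roush conditions should give the (E)-enone from the stabilised ketophosphonate anion without epimerising C7 or cleaving the acetate.

Step 8
Reactants: 11 (4E,6R,8R)-6,10-dimethyl-3-oxoundeca-4,9-dien-8-yl acetate; 12 (tert-butyldimethylsilyloxy)acetaldehyde
Product: 15 (4R,6R)-6-[(1S,2S)-2-(tert-butyldimethylsilyloxy)-4-methyl-5-oxocyclohex-3-en-1-yl]-2-methylhept-2-en-4-yl acetate, via keto aldehyde 13 (not isolated), via aldol adduct 14 (not isolated)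
Conditions: (R)-2-[diphenyl(trimethylsilyloxy)methyl]pyrrolidine (20 mol%), 4-nitrophenol (20 mol%), 12 (3 equiv, slow addition), toluene (2 M in 11), 4 °C → rt; then Bn2NH2+ CF3CO2− (0.5 equiv), toluene, 45 °C
Reagents that add atoms: none
Why: Proposed new method: the secondary amine condenses with 12 to the E-enamine, whose carbon C1 adds to C6 of the phenol-activated enone 11 in an intermolecular Michael addition, and hydrolysis releases δ-keto aldehyde 13; the closest known reaction type is the diarylprolinol silyl ether-catalysed Michael addition of aldehydes to vinyl ketones followed by intramolecular aldol condensation, which has not been shown for a β-alkyl enone. The six-membered ring is then closed by a 6-(enolendo)-exo-trig aldol addition of the ethyl-ketone carbon C3 to the formyl carbon C2 under ammonium-salt catalysis, and E1cB loss of water from 14 gives the C2=C3 enone; C5 cannot compete because it would close a four-membered ring. C1 (S) is set by attack of the enone on the enamine face remote from the CPh2(OSiMe3) group, and C6 (S) by the synclinal, syn-selective approach of the two π systems, which becomes the trans C1/C6 relationship in the ring. The step needs cross-Michael addition to outrun self-aldolisation of 12, which is served by slow addition of 12 to concentrated 11, and it needs catalyst control at C6 because the C7 centre (methyl versus CH2) exerts only a weak bias that may oppose it. C1 can epimerise in 13 through the enamine, but closure with both ring substituents pseudo-equatorial leads to the trans product, and the C9 acetate and the C10=C11 alkene are inert to these weakly acidic amine media.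

Step 9
Reactants: 15 (4R,6R)-6-[(1S,2S)-2-(tert-butyldimethylsilyloxy)-4-methyl-5-oxocyclohex-3-en-1-yl]-2-methylhept-2-en-4-yl acetate
Product: 16 (4R,6R)-6-[(1S,2S)-2-hydroxy-4-methyl-5-oxocyclohex-3-en-1-yl]-2-methylhept-2-en-4-yl acetate
Conditions: HF·pyridine, pyridine, THF, 0 °C → rt
Reagents that add atoms: none
Why: Buffered fluoride cleavage of the secondary allylic silyl ether should leave the acetate, the enone and the trisubstituted alkene untouched.

Step 10
Reactants: 16 (4R,6R)-6-[(1S,2S)-2-hydroxy-4-methyl-5-oxocyclohex-3-en-1-yl]-2-methylhept-2-en-4-yl acetate; 17 angelic acid [(2Z)-2-methylbut-2-enoic acid]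
Product: 19 (1S,6S)-6-[(2R,4R)-4-acetoxy-6-methylhept-5-en-2-yl]-3-methyl-4-oxocyclohex-2-en-1-yl (2Z)-2-methylbut-2-enoate, via mixed anhydride 18 (not isolated)
Conditions: 17, 2,4,6-trichlorobenzoyl chloride, Et3N, toluene, rt; then 16, toluene, 60 °C
Reagents that add atoms: none
Why: Yamaguchi-type esterification through the 2,4,6-trichlorobenzoyl mixed anhydride without a nucleophilic catalyst, the protocol expected to transfer the angeloyl group without isomerisation to the tiglate; the alcohol attacks the less hindered angeloyl carbonyl.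

Step 11
Reactants: 19 (1S,6S)-6-[(2R,4R)-4-acetoxy-6-methylhept-5-en-2-yl]-3-methyl-4-oxocyclohex-2-en-1-yl (2Z)-2-methylbut-2-enoate
Product: 20 (1S,4S,6S)-6-[(2R,4R)-4-acetoxy-6-methylhept-5-en-2-yl]-4-hydroxy-3-methylcyclohex-2-en-1-yl (2Z)-2-methylbut-2-enoate
Conditions: NaBH4, CeCl3·7H2O, MeOH, −78 °C
Reagents that add atoms: none
Why: Luche 1,2-reduction; axial hydride delivery to the half-chair with the C1 and C6 substituents pseudo-equatorial should give the pseudo-equatorial (4S) alcohol, cis to the C6 side chain as is usual for 5-substituted 2-methylcyclohex-2-enones, and the esters are not reduced.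

Step 12
Reactants: 20 (1S,4S,6S)-6-[(2R,4R)-4-acetoxy-6-methylhept-5-en-2-yl]-4-hydroxy-3-methylcyclohex-2-en-1-yl (2Z)-2-methylbut-2-enoate
Product: 21 (1S,4R,6S)-4-acetoxy-6-[(2R,4R)-4-acetoxy-6-methylhept-5-en-2-yl]-3-methylcyclohex-2-en-1-yl (2Z)-2-methylbut-2-enoate
Conditions: PPh3, DIAD, AcOH, THF, 0 °C → rt
Reagents that add atoms: acetic acid, CC(=O)O
Why: Mitsunobu esterification displaces the alkoxyphosphonium by SN2 with inversion, turning the (4S) alcohol into the (4R) acetate cis to the C1 angelate; SN2′ attack at C2 is hindered by the adjacent C1 ester.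

**Compound list**

1 | (S)-3-bromo-2-methylpropan-1-ol | C[C@@H](CO)CBr | starting material
2 | (S)-(3-bromo-2-methylpropoxy)(tert-butyl)dimethylsilane | C[C@@H](CO[Si](C)(C)C(C)(C)C)CBr | intermediate
3 | 3-methylbut-2-enoyl chloride | CC(C)=CC(Cl)=O | starting material
4 | (S)-[3-(tert-butyldimethylsilyloxy)-2-methylpropyl]zinc bromide | C[C@@H](CO[Si](C)(C)C(C)(C)C)C[Zn]Br | intermediate (not isolated)
5 | (R)-7-(tert-butyldimethylsilyloxy)-2,6-dimethylhept-2-en-4-one | C[C@@H](CO[Si](C)(C)C(C)(C)C)CC(=O)C=C(C)C | intermediate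
6 | (4R,6R)-7-(tert-butyldimethylsilyloxy)-2,6-dimethylhept-2-en-4-ol | C[C@@H](CO[Si](C)(C)C(C)(C)C)C[C@H](C=C(C)C)O | intermediate
7 | (4R,6R)-7-(tert-butyldimethylsilyloxy)-2,6-dimethylhept-2-en-4-yl acetate | C[C@@H](CO[Si](C)(C)C(C)(C)C)C[C@H](C=C(C)C)OC(C)=O | intermediate
8 | (4R,6R)-7-hydroxy-2,6-dimethylhept-2-en-4-yl acetate | C[C@@H](CO)C[C@H](C=C(C)C)OC(C)=O | intermediate
9 | (4R,6R)-2,6-dimethyl-7-oxohept-2-en-4-yl acetate | C[C@@H](C=O)C[C@H](C=C(C)C)OC(C)=O | intermediate
10 | diethyl (2-oxobutyl)phosphonate | CCC(=O)CP(=O)(OCC)OCC | starting material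
11 | (4E,6R,8R)-6,10-dimethyl-3-oxoundeca-4,9-dien-8-yl acetate | CCC(=O)/C=C/[C@H](C)C[C@H](C=C(C)C)OC(C)=O | intermediate
12 | (tert-butyldimethylsilyloxy)acetaldehyde | O=CCO[Si](C)(C)C(C)(C)C | starting material
13 | (4R,6R)-6-[(2S,3S)-2-(tert-butyldimethylsilyloxy)-1,5-dioxoheptan-3-yl]-2-methylhept-2-en-4-yl acetate | CC(C)(C)[Si](C)(C)O[C@@H]([C@@H](CC(=O)CC)[C@H](C)C[C@H](C=C(C)C)OC(C)=O)C=O | intermediate (not isolated)
14 | (4R,6R)-6-[(1S,2S)-2-(tert-butyldimethylsilyloxy)-3-hydroxy-4-methyl-5-oxocyclohexyl]-2-methylhept-2-en-4-yl acetate (ring C3 and C4 unassigned) | CC(C)(C)[Si](C)(C)O[C@@H]1C(O)C(C)C(=O)C[C@H]1[C@H](C)C[C@H](C=C(C)C)OC(C)=O | intermediate (not isolated)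
15 | (4R,6R)-6-[(1S,2S)-2-(tert-butyldimethylsilyloxy)-4-methyl-5-oxocyclohex-3-en-1-yl]-2-methylhept-2-en-4-yl acetate | CC(C)(C)[Si](C)(C)O[C@@H]1C=C(C)C(=O)C[C@H]1[C@H](C)C[C@H](C=C(C)C)OC(C)=O | intermediate
16 | (4R,6R)-6-[(1S,2S)-2-hydroxy-4-methyl-5-oxocyclohex-3-en-1-yl]-2-methylhept-2-en-4-yl acetate | O[C@@H]1C=C(C)C(=O)C[C@H]1[C@H](C)C[C@H](C=C(C)C)OC(C)=O | intermediate
17 | angelic acid, (2Z)-2-methylbut-2-enoic acid | C/C=C(/C)C(=O)O | starting material
18 | (2Z)-2-methylbut-2-enoic 2,4,6-trichlorobenzoic anhydride | C/C=C(/C)C(=O)OC(=O)c1c(Cl)cc(Cl)cc1Cl | intermediate (not isolated)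
19 | (1S,6S)-6-[(2R,4R)-4-acetoxy-6-methylhept-5-en-2-yl]-3-methyl-4-oxocyclohex-2-en-1-yl (2Z)-2-methylbut-2-enoate | C/C=C(/C)C(=O)O[C@@H]1C=C(C)C(=O)C[C@H]1[C@H](C)C[C@H](C=C(C)C)OC(C)=O | intermediate
20 | (1S,4S,6S)-6-[(2R,4R)-4-acetoxy-6-methylhept-5-en-2-yl]-4-hydroxy-3-methylcyclohex-2-en-1-yl (2Z)-2-methylbut-2-enoate | C/C=C(/C)C(=O)O[C@@H]1C=C(C)[C@@H](O)C[C@H]1[C@H](C)C[C@H](C=C(C)C)OC(C)=O | intermediate
21 | (1S,4R,6S)-4-acetoxy-6-[(2R,4R)-4-acetoxy-6-methylhept-5-en-2-yl]-3-methylcyclohex-2-en-1-yl (2Z)-2-methylbut-2-enoate | C/C=C(/C)C(=O)O[C@@H]1C=C(C)[C@H](OC(C)=O)C[C@H]1[C@H](C)C[C@H](C=C(C)C)OC(C)=O | target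

**Step count and risks**

Total step count: 12. Longest linear sequence: 12 steps (1 → 21).

Steps most likely to fail:

1. Step 8 (proposed new method). The enamine may fail to add to the β-alkyl, γ-branched enone before 12 is consumed by self-aldolisation, and the weak bias of C7 may erode facial selectivity at C6.

2. Step 12. The allylic alkoxyphosphonium may react by SN2′ substitution or elimination to a diene, or inversion may be incomplete. The fallback sets out from enone 19 and comes back at 21; it replaces inversion by reagent-controlled reduction. Reduction of 19 with the (S)-Me-CBS oxazaborolidine and catecholborane (toluene, −78 °C) should override the substrate bias and give (1S,4R,6S)-6-[(2R,4R)-4-acetoxy-6-methylhept-5-en-2-yl]-4-hydroxy-3-methylcyclohex-2-en-1-yl (2Z)-2-methylbut-2-enoate F1 directly; acetylation (Ac2O, pyridine, DMAP) then gives 21.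

3. Step 10. The (Z)-enoate may isomerise to the (E)-enoate during acyl transfer, or acylation of the hindered hydroxy enone may be slow enough for base-induced decomposition to compete. The fallback sets out from 16 and comes back at 19; it builds the Z-alkene on the ester instead of transferring it. Alcohol 16 is esterified with 2-[bis(2,2,2-trifluoroethoxy)phosphoryl]propanoic acid (DCC, DMAP cat., CH2Cl2) to (1S,6S)-6-[(2R,4R)-4-acetoxy-6-methylhept-5-en-2-yl]-3-methyl-4-oxocyclohex-2-en-1-yl 2-[bis(2,2,2-trifluoroethoxy)phosphoryl]propanoate F2. Still–Gennari olefination of this phosphonate with acetaldehyde (KN(SiMe3)2, 18-crown-6, THF, −78 °C) then forms the (Z)-2-methylbut-2-enoate and gives 19.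

**Further compounds**

F1 | step 12 | (1S,4R,6S)-6-[(2R,4R)-4-acetoxy-6-methylhept-5-en-2-yl]-4-hydroxy-3-methylcyclohex-2-en-1-yl (2Z)-2-methylbut-2-enoate | C/C=C(/C)C(=O)O[C@@H]1C=C(C)[C@H](O)C[C@H]1[C@H](C)C[C@H](C=C(C)C)OC(C)=O
F2 | step 10 | (1S,6S)-6-[(2R,4R)-4-acetoxy-6-methylhept-5-en-2-yl]-3-methyl-4-oxocyclohex-2-en-1-yl 2-[bis(2,2,2-trifluoroethoxy)phosphoryl]propanoate | CC(C(=O)O[C@@H]1C=C(C)C(=O)C[C@H]1[C@H](C)C[C@H](C=C(C)C)OC(C)=O)P(=O)(OCC(F)(F)F)OCC(F)(F)F
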